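The oxolane atoms are O1' and C2'–C5'; the diene carbons run Ca–Cd from C2' to C3 of the isochromenone.

- **Cuts:** the enol-lactone bond O2–C1 and the C3–C4 bond of the isochromenone, the double bonds Cc=Cd and Ca=Cb, the ether bond O1'–C5', and the chain bond C4'–C5'.
- **Forward order:** a tartrate-derived C4 unit (Ca–C2'–C3'–C4') takes up a masked acetyl anion. The oxolane closes as the first ring, two olefinations grow the E,E-diene up to a Weinreb amide, a laterally lithiated chloro-orsellinate is acylated, and the pyranone ring closes last.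
- **Enabling feature:** in the oxolane ring C2' and C3' carry a threo pair of oxygens within the run Ca–C2'–C3'–C4', which is L-threitol atom for atom. C5' lies γ to the C2' oxygen, so a C5' ketone is caught by that oxygen as a five-membered hemiketal, while the C3' oxygen, β to C5', steers the reduction.
- **Stereochemistry:** C2' and C3' come from diethyl L-tartrate and are never touched. C5' comes from substrate-controlled hydride delivery to the ring oxocarbenium ion. Both E alkenes come from stabilised phosphorus reagents.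

Key step: step 9

Remark: the precursor of the key step is drawn and counted as the open-chain hydroxy ketone, although on isolation it will equilibrate with its cyclic hemiketal. PMB = 4-methoxybenzyl, MOM = methoxymethyl.

Step 1
Reactants: 1 diethyl L-tartrate (diethyl (2R,3R)-2,3-dihydroxybutanedioate); 2 4-methoxybenzaldehyde dimethyl acetal
Product: 3 diethyl (4R,5R)-2-(4-methoxyphenyl)-1,3-dioxolane-4,5-dicarboxylate
Conditions: p-TsOH·H2O (cat.), toluene, reflux, MeOH distilled off
Reagents that add atoms: none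
Why: Acid-catalysed transacetalisation driven by removal of methanol ties the two secondary hydroxyls into a 4-methoxybenzylidene acetal without touching the carbinol carbons, and because the diol is C2-symmetric the acetal carbon is not a stereocentre, so a single compound should result.

Step 2
Reactants: 3 diethyl (4R,5R)-2-(4-methoxyphenyl)-1,3-dioxolane-4,5-dicarboxylate
Product: 5 2-O-PMB-L-threitol ((2S,3S)-3-[(4-methoxybenzyl)oxy]butane-1,2,4-triol), via acetal diol 4 (not isolated)
Conditions: LiAlH4, AlCl3, Et2O/CH2Cl2, 0 °C → rt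
Reagents that add atoms: none
Why: Mixed-hydride reduction with chloroalane takes both esters to primary alcohols and then opens the aluminium-activated benzylidene acetal reductively, the standard entry to 2-O-benzyl-type threitols, and the C2 symmetry of 4 makes the two possible C–O cleavages equivalent, so that one hydroxyl (the future C3' oxygen) is singled out as its PMB ether.

Step 3
Reactants: 5 2-O-PMB-L-threitol
Product: 6 (2S)-2-[(4S)-2,2-dimethyl-1,3-dioxolan-4-yl]-2-[(4-methoxybenzyl)oxy]ethan-1-ol
Conditions: 2,2-dimethoxypropane, PPTS (cat.), acetone, rt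
Reagents that add atoms: 2,2-dimethoxypropane, COC(C)(C)OC
Why: Acetonide formation under thermodynamic control (transketalisation) favours the five-membered dioxolane on the vicinal C2'/Ca diol over a 1,3-dioxane that would carry an axial methyl group, which leaves the C4' hydroxyl next to the PMB ether as the only free one.

Step 4
Reactants: 6 (2S)-2-[(4S)-2,2-dimethyl-1,3-dioxolan-4-yl]-2-[(4-methoxybenzyl)oxy]ethan-1-ol
Product: 7 (2S)-2-[(4S)-2,2-dimethyl-1,3-dioxolan-4-yl]-2-[(4-methoxybenzyl)oxy]ethyl trifluoromethanesulfonate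
Conditions: Tf2O, 2,6-lutidine, CH2Cl2, −78 °C
Reagents that add atoms: trifluoromethanesulfonic anhydride, O=S(=O)(OS(=O)(=O)C(F)(F)F)C(F)(F)F
Why: O-Sulfonylation with Tf2O and a hindered pyridine base at low temperature gives the primary triflate, the leaving group of choice for SN2 reactions at a β-branched and β-oxygenated carbon where halides and tosylates react sluggishly.

Step 5
Reactants: 7 the triflate; 8 2-methyl-1,3-dithiane
Product: 10 (4S)-4-{(1S)-1-[(4-methoxybenzyl)oxy]-2-(2-methyl-1,3-dithian-2-yl)ethyl}-2,2-dimethyl-1,3-dioxolane, via lithiated dithiane 9 (not isolated)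
Conditions: 8, n-BuLi, THF, −30 °C; then 7, THF, −78 → −30 °C
Reagents that add atoms: none
Why: Corey–Seebach umpolung, in which the lithiated dithiane acts as an acetyl anion equivalent and displaces the primary triflate in an SN2 reaction at low temperature, forms C4'–C5' without involving a stereocentre.

Step 6
Reactants: 10 the dithiane acetonide
Product: 11 (2S,3S)-3-[(4-methoxybenzyl)oxy]-4-(2-methyl-1,3-dithian-2-yl)butane-1,2-diol
Conditions: AcOH/H2O 4:1, 40 °C
Reagents that add atoms: none
Why: Acid hydrolysis of the terminal acetonide proceeds under conditions that leave the PMB ether and the dithioketal, both stable to aqueous acetic acid, untouched.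

Step 7
Reactants: 11 the dithiane diol
Product: 12 (2S,3S)-1-[(tert-butyldiphenylsilyl)oxy]-3-[(4-methoxybenzyl)oxy]-4-(2-methyl-1,3-dithian-2-yl)butan-2-ol
Conditions: t-BuPh2SiCl, imidazole, CH2Cl2, 0 °C
Reagents that add atoms: tert-butyl(chloro)diphenylsilane, CC(C)(C)[Si](Cl)(c1ccccc1)c1ccccc1
Why: In this sterically controlled silylation the bulky chlorosilane reacts with the primary Ca hydroxyl far faster than with the flanked secondary C2' hydroxyl, and the acid-stable silyl ether blocks the only oxygen that could later compete by six-ring hemiketal formation.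

Step 8
Reactants: 12 the silylated dithiane alcohol
Product: 13 (4S,5S)-6-[(tert-butyldiphenylsilyl)oxy]-5-hydroxy-4-[(4-methoxybenzyl)oxy]hexan-2-one
Conditions: MeI, CaCO3, MeCN/H2O 9:1, 45 °C
Reagents that add atoms: water, O
Why: Alkylative dithiane hydrolysis (S-methylation followed by hydrolysis of the sulfonium salt, with the acid scavenged by CaCO3) unmasks the ketone without an oxidant, so that the electron-rich PMB ether and the free alcohol are not at risk.

Step 9
Reactants: 13 (4S,5S)-6-[(tert-butyldiphenylsilyl)oxy]-5-hydroxy-4-[(4-methoxybenzyl)oxy]hexan-2-one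
Product: 16 tert-butyl({(2S,3S,5S)-3-[(4-methoxybenzyl)oxy]-5-methyloxolan-2-yl}methoxy)diphenylsilane, via cyclic hemiketal 14 (not isolated), via oxocarbenium ion 15 (not isolated)
Conditions: Et3SiH (10 equiv), then BF3·OEt2 (3 equiv), CH2Cl2, −78 °C; Et3N, then aq NaHCO3 at −78 °C
Reagents that add atoms: none
Why: The free C2' hydroxyl of 13 adds reversibly to the C5' carbonyl (5-exo-trig) to give hemiketal 14, BF3 removes the anomeric hydroxyl, and Et3SiH reduces the resulting ring oxocarbenium ion 15, so that the O1'–C5' bond, the oxolane ring and the C5'–H bond all arise in one flask. The closest known reaction type is the Lewis acid/silane reductive etherification of γ-hydroxy ketones, the same process that deoxygenates furanose hemiketals to C-glycosides. In 15 the atoms C2', O1', C5' and C4' are coplanar and C3' is the flap of an envelope; the conformer with the C3' ether oxygen pseudo-axial is favoured because the partly negative oxygen then lies close to the cationic C5'=O1' unit, and since the Ca arm on C2' is cis to that oxygen it becomes pseudo-equatorial in the very same conformer, so the two tartrate-derived substituents reinforce each other. Stereoelectronically preferred attack on the inside face of this envelope (the face towards which C3' is folded, leading to a staggered rather than an eclipsed product) brings hydride in cis to the C3' oxygen, which places the methyl group trans to both the C3' oxygen and the Ca arm and sets C5' as S. Besides this facial selectivity the step needs ring-size selectivity, which the silyl ether on the Ca oxygen secures by leaving the C2' hydroxyl as the only nucleophile, and chemoselectivity, which is secured by having excess silane present before the Lewis acid is added at −78 °C, so that 15 is reduced faster than it can lose a C4' proton and then the C3' ether, and before the PMB ether can ionise.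

Step 10
Reactants: 16 the silylated oxolane
Product: 17 {(2S,3S,5S)-3-[(4-methoxybenzyl)oxy]-5-methyloxolan-2-yl}methanol
Conditions: Bu4NF, THF, 0 °C → rt
Reagents that add atoms: none
Why: Fluoride-mediated cleavage of the silyl ether, driven by the strength of the Si–F bond, frees the primary alcohol while the ether groups and the stereocentres are inert.

Step 11
Reactants: 17 the oxolane methanol
Product: 18 (2R,3S,5S)-3-[(4-methoxybenzyl)oxy]-5-methyloxolane-2-carbaldehyde
Conditions: Dess–Martin periodinane, NaHCO3, CH2Cl2, 0 °C → rt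
Reagents that add atoms: none
Why: Dess–Martin oxidation under bicarbonate buffer is fast, neutral and free of amine base, which should keep the configurationally labile C2' centre (α to the new aldehyde and cis to the C3' ether; the descriptor changes only through CIP ranking) intact, and 18 is carried on without chromatography.

Step 12
Reactants: 18 the aldehyde; 19 (triphenylphosphoranylidene)acetaldehyde
Product: 20 (2E)-3-{(2S,3S,5S)-3-[(4-methoxybenzyl)oxy]-5-methyloxolan-2-yl}prop-2-enal
Conditions: 19 (1.1 equiv), toluene, 40 °C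
Reagents that add atoms: none
Why: Wittig olefination with a stabilised ylide needs no external base, so neither epimerisation at C2' nor β-elimination of the C3' ether should intervene, and the reversible addition typical of stabilised ylides gives the E-enal (Ca=Cb), the α-alkoxy aldehyde reacting faster than the conjugated product.

Step 13
Reactants: 20 the enal; 21 diethyl {2-[methoxy(methyl)amino]-2-oxoethyl}phosphonate
Product: 23 (2E,4E)-N-methoxy-N-methyl-5-{(2S,3S,5S)-3-[(4-methoxybenzyl)oxy]-5-methyloxolan-2-yl}penta-2,4-dienamide, via sodium phosphonate anion 22 (not isolated)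
Conditions: 21, NaH, THF, 0 °C; then 20, −20 → 0 °C
Reagents that add atoms: none
Why: Horner–Wadsworth–Emmons olefination with the preformed, weakly basic phosphonoacetamide anion sets Cc=Cd as E and delivers the acyl donor for the arene coupling directly at the Weinreb amide level.

Step 14
Reactants: 24 methyl 2,4-dihydroxy-6-methylbenzoate (methyl orsellinate)
Product: 25 methyl 3-chloro-4,6-dihydroxy-2-methylbenzoate
Conditions: SO2Cl2 (1.0 equiv), Et2O, 0 °C
Reagents that add atoms: sulfuryl chloride, ClS(Cl)(=O)=O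
Why: Electrophilic aromatic chlorination of the resorcinol ring with one equivalent of SO2Cl2 should go to the position para to the hydrogen-bonded hydroxyl and next to the methyl group, the site chlorinated in the same way in resorcylic acid lactones, rather than to the crowded position between the two hydroxyls.

Step 15
Reactants: 25 methyl 3-chloro-4,6-dihydroxy-2-methylbenzoate
Product: 26 methyl 3-chloro-4,6-bis(methoxymethoxy)-2-methylbenzoate
Conditions: NaH, MOMCl, DMF, 0 °C → rt
Reagents that add atoms: chloromethyl methyl ether, COCCl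
Why: Williamson-type O-alkylation of both phenoxides, NaH being needed for the chelated hydroxyl ortho to the ester, installs acetal ethers that tolerate amide bases and DDQ.

Step 16
Reactants: 26 the bis-MOM toluate; 23 the dienyl Weinreb amide
Product: 29 methyl 3-chloro-4,6-bis(methoxymethoxy)-2-[(3E,5E)-6-{(2S,3S,5S)-3-[(4-methoxybenzyl)oxy]-5-methyloxolan-2-yl}-2-oxohexa-3,5-dien-1-yl]benzoate, via lithiated toluate 27 (not isolated), via chelated tetrahedral adduct 28 (not isolated)
Conditions: 26 (2.2 equiv), LiN(i-Pr)2 (2.1 equiv), THF, −78 °C; then 23, −78 °C; AcOH/THF quench at −78 °C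
Reagents that add atoms: none
Why: Lateral lithiation of the o-toluate followed by acylation with a Weinreb amide, a coupling established for this very chlorinated resorcylate pattern with α,β-unsaturated Weinreb amides, forms C3–C4, while adduct 28 survives as a chelate until the cold quench, which prevents over-addition, and the arene is used in excess so that no free amide base meets 23.

Step 17
Reactants: 29 the keto ester
Product: 30 5-chloro-6,8-bis(methoxymethoxy)-3-[(1E,3E)-4-{(2S,3S,5S)-3-[(4-methoxybenzyl)oxy]-5-methyloxolan-2-yl}buta-1,3-dien-1-yl]-1H-isochromen-1-one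
Conditions: DBU (0.5 equiv), 4 Å MS, toluene, 50 °C
Reagents that add atoms: none
Why: In this base-catalysed enol lactonisation the doubly activated C4 methylene is enolised by DBU and the enolate oxygen attacks the neighbouring ester (6-exo-trig) with loss of methanol, which the sieves take up, a cyclisation known as the unwanted side reaction of benzylic keto resorcylates and driven here by the extended conjugation of the isochromenone.

Step 18
Reactants: 30 the fully protected isochromenone
Product: 31 5-chloro-3-{(1E,3E)-4-[(2S,3S,5S)-3-hydroxy-5-methyloxolan-2-yl]buta-1,3-dien-1-yl}-6,8-bis(methoxymethoxy)-1H-isochromen-1-one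
Conditions: DDQ, CH2Cl2/pH 7 buffer 10:1, 0 °C
Reagents that add atoms: none
Why: Oxidative PMB cleavage with DDQ (hydride abstraction from the electron-rich benzylic position, then hydrolysis of the oxocarbenium ion) is selective for the PMB ether over the acceptor-substituted arene and the lactone-conjugated diene, and MOM ethers are inert.

Step 19
Reactants: 31 the bis-MOM ether
Product: 32 5-chloro-6,8-dihydroxy-3-{(1E,3E)-4-[(2S,3S,5S)-3-hydroxy-5-methyloxolan-2-yl]buta-1,3-dien-1-yl}-1H-isochromen-1-one (target)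
Conditions: HCl (1.25 M in MeOH), CH2Cl2, 0 °C → rt
Reagents that add atoms: none
Why: Acid-catalysed acetal exchange with methanol removes the two phenolic MOM ethers, whose phenols are good leaving groups on this electron-poor ring, under conditions mild enough for the allylic C2'–O1' ether, whose ionisation is disfavoured by the adjacent hydroxyl-bearing carbon and the electron-withdrawing isochromenone.

Compound list
1 | diethyl L-tartrate | CCOC(=O)[C@H](O)[C@@H](O)C(=O)OCC | starting material
2 | 4-methoxybenzaldehyde dimethyl acetal | COC(OC)c1ccc(OC)cc1 | starting material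
3 | diethyl (4R,5R)-2-(4-methoxyphenyl)-1,3-dioxolane-4,5-dicarboxylate | CCOC(=O)[C@@H]1OC(c2ccc(OC)cc2)O[C@H]1C(=O)OCC | intermediate
4 | [(4S,5S)-2-(4-methoxyphenyl)-1,3-dioxolane-4,5-diyl]dimethanol (not isolated) | OC[C@@H]1OC(c2ccc(OC)cc2)O[C@H]1CO | intermediate
5 | 2-O-PMB-L-threitol, (2S,3S)-3-[(4-methoxybenzyl)oxy]butane-1,2,4-triol | OC[C@H](OCc1ccc(OC)cc1)[C@H](CO)O | intermediate
6 | (2S)-2-[(4S)-2,2-dimethyl-1,3-dioxolan-4-yl]-2-[(4-methoxybenzyl)oxy]ethan-1-ol | OC[C@H](OCc1ccc(OC)cc1)[C@@H]1COC(C)(C)O1 | intermediate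
7 | (2S)-2-[(4S)-2,2-dimethyl-1,3-dioxolan-4-yl]-2-[(4-methoxybenzyl)oxy]ethyl trifluoromethanesulfonate | O=S(=O)(OC[C@H](OCc1ccc(OC)cc1)[C@@H]1COC(C)(C)O1)C(F)(F)F | intermediate
8 | 2-methyl-1,3-dithiane | CC1SCCCS1 | starting material
9 | 2-lithio-2-methyl-1,3-dithiane (not isolated) | [Li]C1(C)SCCCS1 | intermediate
10 | (4S)-4-{(1S)-1-[(4-methoxybenzyl)oxy]-2-(2-methyl-1,3-dithian-2-yl)ethyl}-2,2-dimethyl-1,3-dioxolane | CC1(SCCCS1)C[C@H](OCc1ccc(OC)cc1)[C@@H]1COC(C)(C)O1 | intermediate
11 | (2S,3S)-3-[(4-methoxybenzyl)oxy]-4-(2-methyl-1,3-dithian-2-yl)butane-1,2-diol | CC1(SCCCS1)C[C@H](OCc1ccc(OC)cc1)[C@H](CO)O | intermediate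
12 | (2S,3S)-1-[(tert-butyldiphenylsilyl)oxy]-3-[(4-methoxybenzyl)oxy]-4-(2-methyl-1,3-dithian-2-yl)butan-2-ol | CC1(SCCCS1)C[C@H](OCc1ccc(OC)cc1)[C@H](CO[Si](c1ccccc1)(c1ccccc1)C(C)(C)C)O | intermediate
13 | (4S,5S)-6-[(tert-butyldiphenylsilyl)oxy]-5-hydroxy-4-[(4-methoxybenzyl)oxy]hexan-2-one (key-step precursor) | CC(=O)C[C@H](OCc1ccc(OC)cc1)[C@H](CO[Si](c1ccccc1)(c1ccccc1)C(C)(C)C)O | intermediate
14 | (4S,5S)-5-{[(tert-butyldiphenylsilyl)oxy]methyl}-4-[(4-methoxybenzyl)oxy]-2-methyloxolan-2-ol, both anomers (not isolated) | CC1(O)C[C@H](OCc2ccc(OC)cc2)[C@H](CO[Si](c2ccccc2)(c2ccccc2)C(C)(C)C)O1 | intermediate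
15 | (2S,3S)-2-{[(tert-butyldiphenylsilyl)oxy]methyl}-3-[(4-methoxybenzyl)oxy]-5-methyl-3,4-dihydro-2H-furan-1-ium (not isolated) | CC1=[O+][C@@H](CO[Si](c2ccccc2)(c2ccccc2)C(C)(C)C)[C@@H](OCc2ccc(OC)cc2)C1 | intermediate
16 | tert-butyl({(2S,3S,5S)-3-[(4-methoxybenzyl)oxy]-5-methyloxolan-2-yl}methoxy)diphenylsilane (key-step product) | C[C@H]1C[C@H](OCc2ccc(OC)cc2)[C@H](CO[Si](c2ccccc2)(c2ccccc2)C(C)(C)C)O1 | intermediate
17 | {(2S,3S,5S)-3-[(4-methoxybenzyl)oxy]-5-methyloxolan-2-yl}methanol | C[C@H]1C[C@H](OCc2ccc(OC)cc2)[C@H](CO)O1 | intermediate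
18 | (2R,3S,5S)-3-[(4-methoxybenzyl)oxy]-5-methyloxolane-2-carbaldehyde | C[C@H]1C[C@H](OCc2ccc(OC)cc2)[C@H](C=O)O1 | intermediate
19 | (triphenylphosphoranylidene)acetaldehyde | O=CC=P(c1ccccc1)(c1ccccc1)c1ccccc1 | starting material
20 | (2E)-3-{(2S,3S,5S)-3-[(4-methoxybenzyl)oxy]-5-methyloxolan-2-yl}prop-2-enal | C[C@H]1C[C@H](OCc2ccc(OC)cc2)[C@H](/C=C/C=O)O1 | intermediate
21 | diethyl {2-[methoxy(methyl)amino]-2-oxoethyl}phosphonate | CCOP(=O)(CC(=O)N(C)OC)OCC | starting material
22 | sodium salt of 21 (not isolated) | CCOP(=O)([CH-]C(=O)N(C)OC)OCC.[Na+] | intermediate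
23 | (2E,4E)-N-methoxy-N-methyl-5-{(2S,3S,5S)-3-[(4-methoxybenzyl)oxy]-5-methyloxolan-2-yl}penta-2,4-dienamide | C[C@H]1C[C@H](OCc2ccc(OC)cc2)[C@H](/C=C/C=C/C(=O)N(C)OC)O1 | intermediate
24 | methyl 2,4-dihydroxy-6-methylbenzoate | COC(=O)c1c(C)cc(O)cc1O | starting material
25 | methyl 3-chloro-4,6-dihydroxy-2-methylbenzoate | COC(=O)c1c(C)c(Cl)c(O)cc1O | intermediate
26 | methyl 3-chloro-4,6-bis(methoxymethoxy)-2-methylbenzoate | COCOc1cc(OCOC)c(C(=O)OC)c(C)c1Cl | intermediate
27 | methyl 3-chloro-2-(lithiomethyl)-4,6-bis(methoxymethoxy)benzoate (not isolated) | COCOc1cc(OCOC)c(C(=O)OC)c(C[Li])c1Cl | intermediate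
28 | lithium alkoxide of the N-methoxy-N-methyl hemiaminal from 27 and 23, new centre undefined (not isolated) | C[C@H]1C[C@H](OCc2ccc(OC)cc2)[C@H](/C=C/C=C/C(O[Li])(Cc2c(Cl)c(OCOC)cc(OCOC)c2C(=O)OC)N(C)OC)O1 | intermediate
29 | methyl 3-chloro-4,6-bis(methoxymethoxy)-2-[(3E,5E)-6-{(2S,3S,5S)-3-[(4-methoxybenzyl)oxy]-5-methyloxolan-2-yl}-2-oxohexa-3,5-dien-1-yl]benzoate | C[C@H]1C[C@H](OCc2ccc(OC)cc2)[C@H](/C=C/C=C/C(=O)Cc2c(Cl)c(OCOC)cc(OCOC)c2C(=O)OC)O1 | intermediate
30 | 5-chloro-6,8-bis(methoxymethoxy)-3-[(1E,3E)-4-{(2S,3S,5S)-3-[(4-methoxybenzyl)oxy]-5-methyloxolan-2-yl}buta-1,3-dien-1-yl]-1H-isochromen-1-one | C[C@H]1C[C@H](OCc2ccc(OC)cc2)[C@H](/C=C/C=C/c2cc3c(Cl)c(OCOC)cc(OCOC)c3c(=O)o2)O1 | intermediate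
31 | 5-chloro-3-{(1E,3E)-4-[(2S,3S,5S)-3-hydroxy-5-methyloxolan-2-yl]buta-1,3-dien-1-yl}-6,8-bis(methoxymethoxy)-1H-isochromen-1-one | C[C@H]1C[C@H](O)[C@H](/C=C/C=C/c2cc3c(Cl)c(OCOC)cc(OCOC)c3c(=O)o2)O1 | intermediate
32 | 5-chloro-6,8-dihydroxy-3-{(1E,3E)-4-[(2S,3S,5S)-3-hydroxy-5-methyloxolan-2-yl]buta-1,3-dien-1-yl}-1H-isochromen-1-one | C[C@H]1C[C@H](O)[C@H](/C=C/C=C/c2cc3c(Cl)c(O)cc(O)c3c(=O)o2)O1 | target

Total step count: 19 (17 in the main line, 2 for the arene).
Longest linear sequence: 17 steps from 1 (steps 1–13 and 16–19).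

Steps most likely to fail

1. **Step 16.**
   - Risk: the stabilised benzylic anion may add to the dienamide in the conjugate sense, may act as a base towards the C2' hydrogen, or may condense with its own ester.
   - Fallback: the arene is made into a complete isochromenone first, and the diene is finished by olefination instead of acylation. This sets out from 26 and enal 20 and comes back at 30.
   - Lithiation of 26 as in step 16 and acylation with N-methoxy-N-methylacetamide should give methyl 3-chloro-4,6-bis(methoxymethoxy)-2-(2-oxopropyl)benzoate F1.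
   - DBU should close this to 5-chloro-6,8-bis(methoxymethoxy)-3-methyl-1H-isochromen-1-one F2.
   - Deprotonation of the C3 methyl group with two equivalents of LiN(i-Pr)2, followed by ClP(O)(OEt)2, should give diethyl {[5-chloro-6,8-bis(methoxymethoxy)-1-oxo-1H-isochromen-3-yl]methyl}phosphonate F3.
   - Horner–Wadsworth–Emmons reaction of the lithium salt of F3 (LiN(SiMe3)2, THF, −78 °C) with 20 forms Cc=Cd and gives 30. Steps 13, 16 and 17 drop out, and the oxolane fragment never meets a benzylic organolithium.

2. **Step 9.**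
   - Risk: poor facial selectivity at C5', loss of the PMB group under the Lewis acid, or proton loss from the cation followed by elimination and aromatisation.
   - Fallback: the same O1'–C5' bond is closed on an alkene rather than on a ketone, by a reaction whose 2,5-trans preference does not rest on the C3' substituent. This sets out from triflate 7 and comes back at 16.
   - CuBr-catalysed coupling of 7 with CH2=CHMgBr should give (4S)-4-{(1S)-1-[(4-methoxybenzyl)oxy]but-3-en-1-yl}-2,2-dimethyl-1,3-dioxolane F4.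
   - Aqueous acetic acid gives (2S,3S)-3-[(4-methoxybenzyl)oxy]hex-5-ene-1,2-diol F5.
   - t-BuPh2SiCl/imidazole gives (2S,3S)-1-[(tert-butyldiphenylsilyl)oxy]-3-[(4-methoxybenzyl)oxy]hex-5-en-2-ol F6.
   - Mukaiyama aerobic oxidative cyclisation is reliably 2,5-trans-selective for pent-4-en-1-ols. The conditions are bis(1-morpholinocarbamoyl-4,4-dimethylpentane-1,3-dionato)cobalt (cat.), O2, t-BuOOH, i-PrOH, 55 °C. It should give {(2R,4S,5S)-5-{[(tert-butyldiphenylsilyl)oxy]methyl}-4-[(4-methoxybenzyl)oxy]oxolan-2-yl}methanol F7.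
   - TsCl/pyridine gives {(2R,4S,5S)-5-{[(tert-butyldiphenylsilyl)oxy]methyl}-4-[(4-methoxybenzyl)oxy]oxolan-2-yl}methyl 4-methylbenzenesulfonate F8.
   - LiBHEt3 reduces its C–O bond to the methyl group of 16.

3. **Step 5.**
   - Risk: E2 elimination or decomposition of the β-oxygenated triflate may outrun substitution by the hindered tertiary carbanion.
   - Fallback: a small linear carbon nucleophile is used, and the ketone comes from alkyne hydration instead of dithiane hydrolysis. This sets out from 7 and comes back at 13.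
   - HC≡CLi·H2NCH2CH2NH2 in THF/DMPU should convert 7 into (4S)-4-{(1S)-1-[(4-methoxybenzyl)oxy]but-3-yn-1-yl}-2,2-dimethyl-1,3-dioxolane F9.
   - Aqueous acetic acid gives (2S,3S)-3-[(4-methoxybenzyl)oxy]hex-5-yne-1,2-diol F10.
   - Selective silylation gives (2S,3S)-1-[(tert-butyldiphenylsilyl)oxy]-3-[(4-methoxybenzyl)oxy]hex-5-yn-2-ol F11.
   - Markovnikov hydration with Ph3PAuCl/AgOTf (cat.) in wet 1,4-dioxane is assisted by 5-exo-dig attack of the C2' hydroxyl on the activated alkyne. It should deliver 13 in equilibrium with 14.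

Further compounds
F1 | step 16 | methyl 3-chloro-4,6-bis(methoxymethoxy)-2-(2-oxopropyl)benzoate | CC(=O)Cc1c(Cl)c(OCOC)cc(OCOC)c1C(=O)OC
F2 | step 16 | 5-chloro-6,8-bis(methoxymethoxy)-3-methyl-1H-isochromen-1-one | Cc1cc2c(Cl)c(OCOC)cc(OCOC)c2c(=O)o1
F3 | step 16 | diethyl {[5-chloro-6,8-bis(methoxymethoxy)-1-oxo-1H-isochromen-3-yl]methyl}phosphonate | CCOP(=O)(Cc1cc2c(Cl)c(OCOC)cc(OCOC)c2c(=O)o1)OCC
F4 | step 9 | (4S)-4-{(1S)-1-[(4-methoxybenzyl)oxy]but-3-en-1-yl}-2,2-dimethyl-1,3-dioxolane | C=CC[C@H](OCc1ccc(OC)cc1)[C@@H]1COC(C)(C)O1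
F5 | step 9 | (2S,3S)-3-[(4-methoxybenzyl)oxy]hex-5-ene-1,2-diol | C=CC[C@H](OCc1ccc(OC)cc1)[C@H](CO)O
F6 | step 9 | (2S,3S)-1-[(tert-butyldiphenylsilyl)oxy]-3-[(4-methoxybenzyl)oxy]hex-5-en-2-ol | C=CC[C@H](OCc1ccc(OC)cc1)[C@H](CO[Si](c1ccccc1)(c1ccccc1)C(C)(C)C)O
F7 | step 9 | {(2R,4S,5S)-5-{[(tert-butyldiphenylsilyl)oxy]methyl}-4-[(4-methoxybenzyl)oxy]oxolan-2-yl}methanol | OC[C@H]1C[C@H](OCc2ccc(OC)cc2)[C@H](CO[Si](c2ccccc2)(c2ccccc2)C(C)(C)C)O1
F8 | step 9 | {(2R,4S,5S)-5-{[(tert-butyldiphenylsilyl)oxy]methyl}-4-[(4-methoxybenzyl)oxy]oxolan-2-yl}methyl 4-methylbenzenesulfonate | Cc1ccc(cc1)S(=O)(=O)OC[C@H]1C[C@H](OCc2ccc(OC)cc2)[C@H](CO[Si](c2ccccc2)(c2ccccc2)C(C)(C)C)O1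
F9 | step 5 | (4S)-4-{(1S)-1-[(4-methoxybenzyl)oxy]but-3-yn-1-yl}-2,2-dimethyl-1,3-dioxolane | C#CC[C@H](OCc1ccc(OC)cc1)[C@@H]1COC(C)(C)O1
F10 | step 5 | (2S,3S)-3-[(4-methoxybenzyl)oxy]hex-5-yne-1,2-diol | C#CC[C@H](OCc1ccc(OC)cc1)[C@H](CO)O
F11 | step 5 | (2S,3S)-1-[(tert-butyldiphenylsilyl)oxy]-3-[(4-methoxybenzyl)oxy]hex-5-yn-2-ol | C#CC[C@H](OCc1ccc(OC)cc1)[C@H](CO[Si](c1ccccc1)(c1ccccc1)C(C)(C)C)O
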